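The route rests on cutting the C13–C16 bond of the bicyclo[3.2.1]octane. A monovalent-gold-catalysed 5-exo-dig addition of a C12–C13 silyl enol ether to the propargyl arm on quaternary C8 closes the five-membered ring (C8, C14, C13, C16, C15) last and sets the C13 bridgehead, the C12 ketone and the C16=C17 methylene in one operation. It exploits the 1,3-relationship across cyclohexanone ring C between enolisable C13 and C8. The precursor, a 4-formyl-4-propargylcyclohexanone bearing ring A at C9, comes from two Diels–Alder reactions (auxiliary-controlled for C4/C10, catalyst-controlled for C8/C9). The two carboxyls travel as their cis-anhydride and are released by hydrolysis at the end.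

Key step: step 15

Remark: kaurane atom numbers (C1–C20) are used throughout; tert-butyl 2-(triphenylphosphoranylidene)propanoate and pent-4-ynal are taken as purchasable (otherwise one step each from tert-butyl 2-bromopropanoate or pent-4-yn-1-ol).

Step 1
Reactants: 1 acrolein; 2 ethyl 2-(triphenylphosphoranylidene)propanoate
Product: 3 ethyl (2E)-2-methylpenta-2,4-dienoate
Conditions: CH2Cl2, 0 °C to rt
Reagents that add atoms: none
Why: Wittig olefination with a stabilised α-methyl ylide is (E)-selective, so the ester (later the "outside" CH2O group of the diene) is trans to the vinyl group.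

Step 2
Reactants: 3 ethyl (2E)-2-methylpenta-2,4-dienoate
Product: 4 (2E)-2-methylpenta-2,4-dien-1-ol
Conditions: i-Bu2AlH (2.2 equiv), CH2Cl2, −78 °C; Rochelle salt work-up
Reagents that add atoms: none
Why: 1,2-hydride reduction of the conjugated ester leaves the (E)-diene untouched.

Step 3
Reactants: 4 (2E)-2-methylpenta-2,4-dien-1-ol
Product: 5 triethyl{[(2E)-2-methylpenta-2,4-dien-1-yl]oxy}silane
Conditions: Et3SiCl, imidazole, CH2Cl2, 0 °C
Reagents that add atoms: chlorotriethylsilane, CC[Si](Cl)(CC)CC
Why: silylation of the primary alcohol gives an ether that should survive steps 6–9 and be oxidised directly in step 10.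

Step 4
Reactants: 6 glyoxylic acid monohydrate; 7 tert-butyl 2-(triphenylphosphoranylidene)propanoate
Product: 8 (2E)-4-tert-butoxy-3-methyl-4-oxobut-2-enoic acid
Conditions: CH2Cl2, 0 °C to rt
Reagents that add atoms: none
Why: Wittig olefination of glyoxylic acid with a stabilised ylide gives the (E)-alkene (carboxyl trans to the ester), the mesaconate geometry needed for the cycloaddition.

Step 5
Reactants: 8 (2E)-4-tert-butoxy-3-methyl-4-oxobut-2-enoic acid; 9 (4R)-4-benzyl-1,3-oxazolidin-2-one
Product: 11 (4R)-4-benzyl-3-[(2E)-4-tert-butoxy-3-methyl-4-oxobut-2-enoyl]-1,3-oxazolidin-2-one, via mixed pivalic anhydride 10 (not isolated)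
Conditions: t-BuCOCl, Et3N, THF, −20 °C; then 9, LiCl, rt
Reagents that add atoms: none
Why: mixed-anhydride N-acylation of the oxazolidinone, in which the hindered pivaloyl carbonyl is not attacked.

Step 6
Reactants: 5 triethyl{[(2E)-2-methylpenta-2,4-dien-1-yl]oxy}silane; 11 acyl oxazolidinone
Product: 12 ring-A cycloadduct (cyclohexene bearing C4, C5 and C10)
Conditions: Et2AlCl (1.6 equiv), CH2Cl2, −78 to −30 °C
Reagents that add atoms: none
Why: auxiliary-controlled Diels–Alder reaction of the aluminium-chelated s-cis acylimide: the diene should add to the face opposite the benzyl group, endo to the imide carbonyl, with the unsubstituted terminus C3 bonding to the β-carbon C4 and the disubstituted terminus C10 to C5, which fixes C4 and C10 (outside CH2OSiEt3 cis to the acyl group and the C4 methyl, inside methyl cis to CO2t-Bu) and leaves the C5 acyl group trans to CO2t-Bu.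

Step 7
Reactants: 12 ring-A cycloadduct
Product: 13 ring-A carboxylic acid (C6 acid, C19 tert-butyl ester)
Conditions: LiOH, H2O2, THF/H2O, 0 °C; Na2SO3; HCl to pH 3
Reagents that add atoms: hydrogen peroxide, OO
Why: hydroperoxide anion attacks the exocyclic imide carbonyl selectively (auxiliary cleavage by acyl substitution) and no stereocentre is touched at 0 °C.

Step 8
Reactants: 13 ring-A carboxylic acid
Product: 16 cis-fused ring-A anhydride, via trans-diacid 14 (not isolated), via trans-fused anhydride 15 (not isolated)
Conditions: Me3SiOTf, 2,6-lutidine, CH2Cl2, 0 °C; brief aq. work-up; then Ac2O, NaOAc, 100 °C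
Reagents that add atoms: none
Why: buffered silyl-triflate cleavage of the tert-butyl ester should spare the primary triethylsilyl ether, acetic anhydride closes the trans-fused anhydride, and acetate then epimerises C5 (the only enolisable stereocentre) to the more stable cis-fused anhydride, so that C6 ends cis to C19 and to the C10 methyl under thermodynamic control.

Step 9
Reactants: 16 cis-fused ring-A anhydride
Product: 17 saturated ring-A anhydride
Conditions: H2 (1 atm), Pd/C, EtOAc, rt
Reagents that add atoms: none
Why: heterogeneous hydrogenation of the only C=C bond (C1=C2) creates no stereocentre and the silyl ether is stable in ethyl acetate.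

Step 10
Reactants: 17 saturated ring-A anhydride; 18 1-(triphenylphosphoranylidene)propan-2-one
Product: 20 ring-A (E)-enone, via ring-A aldehyde 19 (not isolated)
Conditions: (COCl)2, DMSO, CH2Cl2, −78 to −30 °C; Et3N; then 18, CHCl3, 60 °C
Reagents that add atoms: none
Why: Swern conditions oxidise a primary triethylsilyl ether directly to the aldehyde without releasing a free alcohol that could open the anhydride, and the Wittig reaction with the stabilised ylide gives the (E)-enone.

Step 11
Reactants: 20 ring-A (E)-enone
Product: 21 ring-A 2-silyloxy-1,3-diene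
Conditions: t-BuMe2SiOTf, Et3N, CH2Cl2, 0 °C
Reagents that add atoms: tert-butyldimethylsilyl trifluoromethanesulfonate, CC(C)(C)[Si](C)(C)OS(=O)(=O)C(F)(F)F
Why: amine/silyl-triflate enolisation of the methyl ketone can only give the 2-silyloxydiene because C10 is quaternary and there is no γ-hydrogen (silyl dienol ether formation).

Step 12
Reactants: 22 pent-4-ynal; 23 formaldehyde
Product: 24 2-methylidenepent-4-ynal
Conditions: 37 % aq. HCHO, pyrrolidine (10 mol %), EtCO2H (10 mol %), i-PrOH, 45 °C
Reagents that add atoms: none
Why: amine-catalysed Mannich condensation with formaldehyde followed by elimination (α-methylenation of an aldehyde).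

Step 13
Reactants: 21 ring-A 2-silyloxy-1,3-diene; 24 2-methylidenepent-4-ynal
Product: 26 keto aldehyde (ring C closed), via silyl enol ether cycloadduct 25 (not isolated)
Conditions: (S)-3,3-diphenyl-1-(o-tolyl)pyrrolo-oxazaborolidine·HNTf2 (20 mol %), CH2Cl2, −78 to −40 °C; then 1 M HCl, THF, 0 °C
Reagents that add atoms: none
Why: enantioselective Diels–Alder reaction of a 2-substituted acrolein under chiral oxazaborolidinium catalysis: the silyloxy group (para) and the C9 substituent (ortho) both direct C13 to C14 and C9 to C8, the formyl group is endo so that CHO ends cis and the propargyl arm trans to ring A, and the catalyst enantiomer is chosen to leave the Si face of C8 open, which fixes C8 and C9 relative to C10; acid work-up hydrolyses the silyl enol ether.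

Step 14
Reactants: 26 keto aldehyde
Product: 27 C12=C13 triisopropylsilyl enol ether
Conditions: i-Pr3SiOTf, Et3N, CH2Cl2, −78 to −20 °C
Reagents that add atoms: triisopropylsilyl trifluoromethanesulfonate, CC(C)[Si](C(C)C)(C(C)C)OS(=O)(=O)C(F)(F)F
Why: soft enolisation with a bulky silyl triflate should remove the more accessible C13 proton, because C11 is shielded by C9 and its fully substituted neighbours C8 and C10, and the aldehyde has no α-hydrogen (regioselective silyl enol ether formation).

Step 15
Reactants: 27 C12=C13 triisopropylsilyl enol ether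
Product: 28 bicyclo[3.2.1]octane anhydride (anhydride of the target)
Conditions: Ph3PAuCl (10 mol %), AgBF4 (10 mol %), CH2Cl2/H2O (10:1), 40 °C
Reagents that add atoms: none
Why: Cationic monovalent gold coordinates the C16≡C17 alkyne of the propargyl arm on C8, the C12=C13 silyl enol ether attacks C16 through C13 anti to gold, and the vinylgold oxocarbenium loses silicon to water and is protodeaurated to the exocyclic C16=C17 methylene. The closest known reaction type is the gold-catalysed carbocyclisation of silyl enol ethers onto alkynes (Conia-ene type) used for bicyclo[3.2.1]octanes. Ring D (C8–C14–C13–C16–C15) closes in the 5-exo-dig mode and is the last ring formed. The new stereocentre C13 is set by the substrate, because the two-atom C15–C16 bridge can only span C8 and C13 on the face of ring C that carries the propargyl arm, so C13 follows from C8. The step needs C13 rather than C11 as the nucleophile and carbon rather than the C7 formyl oxygen to attack the alkyne; the first is secured by the regiodefined enol ether, the second by the higher nucleophilicity of the enol ether over a neopentyl, non-enolisable aldehyde. The reactive chair places the propargyl arm and ring A trans-diaxial on ring C, which should be tolerated because C12 is trigonal.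

Step 16
Reactants: 28 bicyclo[3.2.1]octane anhydride
Product: 29 target diacid (CNP0320711.1)
Conditions: 0.2 M aq. NaOH, THF, 0 °C to rt; then cold 1 M HCl to pH 3
Reagents that add atoms: water, O
Why: hydroxide opens the cyclic anhydride at the less hindered C6 carbonyl (acyl substitution) and cold acidification liberates the diacid; no stereocentre is touched, since C8 has no hydrogen and bridgehead C13 cannot enolise.

Compound list
1 | acrolein (prop-2-enal) | C=CC=O | starting material
2 | ethyl 2-(triphenylphosphoranylidene)propanoate | CCOC(=O)C(C)=P(c1ccccc1)(c1ccccc1)c1ccccc1 | starting material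
3 | ethyl (2E)-2-methylpenta-2,4-dienoate | CCOC(=O)/C(C)=C/C=C | intermediate
4 | (2E)-2-methylpenta-2,4-dien-1-ol | OC/C(C)=C/C=C | intermediate
5 | triethyl{[(2E)-2-methylpenta-2,4-dien-1-yl]oxy}silane | CC[Si](CC)(CC)OC/C(C)=C/C=C | intermediate
6 | glyoxylic acid monohydrate (2,2-dihydroxyacetic acid) | OC(O)C(=O)O | starting material
7 | tert-butyl 2-(triphenylphosphoranylidene)propanoate | CC(C(=O)OC(C)(C)C)=P(c1ccccc1)(c1ccccc1)c1ccccc1 | starting material
8 | (2E)-4-tert-butoxy-3-methyl-4-oxobut-2-enoic acid | OC(=O)/C=C(\C)C(=O)OC(C)(C)C | intermediate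
9 | (4R)-4-benzyl-1,3-oxazolidin-2-one | O=C1N[C@H](Cc2ccccc2)CO1 | starting material
10 | mixed anhydride of 8 with pivalic acid | CC(C)(C)C(=O)OC(=O)/C=C(\C)C(=O)OC(C)(C)C | intermediate
11 | (4R)-4-benzyl-3-[(2E)-4-tert-butoxy-3-methyl-4-oxobut-2-enoyl]-1,3-oxazolidin-2-one | O=C1OC[C@@H](Cc2ccccc2)N1C(=O)/C=C(\C)C(=O)OC(C)(C)C | intermediate
12 | tert-butyl 2-{[(4R)-4-benzyl-2-oxo-1,3-oxazolidin-3-yl]carbonyl}-1,3-dimethyl-3-[(triethylsilyloxy)methyl]cyclohex-4-ene-1-carboxylate (ring carbons 1, 2, 3 = C4, C5, C10; acyl group cis to the C4 methyl and to CH2OSiEt3, trans to CO2t-Bu and the C10 methyl) | CC[Si](CC)(CC)OC[C@]1(C)C=CC[C@@](C)(C(=O)OC(C)(C)C)[C@@H]1C(=O)N1C(=O)OC[C@H]1Cc1ccccc1 | intermediate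
13 | 2-(tert-butoxycarbonyl)-2,6-dimethyl-6-[(triethylsilyloxy)methyl]cyclohex-3-ene-1-carboxylic acid (CO2H cis to the C4 methyl and to CH2OSiEt3, trans to CO2t-Bu and the C10 methyl) | CC[Si](CC)(CC)OC[C@]1(C)C=CC[C@@](C)(C(=O)OC(C)(C)C)[C@@H]1C(=O)O | intermediate
14 | 1,3-dimethyl-3-[(triethylsilyloxy)methyl]cyclohex-4-ene-1,2-dicarboxylic acid, trans-diacid (C6 carboxyl trans to C19 carboxyl, cis to CH2OSiEt3) | CC[Si](CC)(CC)OC[C@]1(C)C=CC[C@@](C)(C(=O)O)[C@@H]1C(=O)O | intermediate
15 | trans-fused anhydride of 14 | CC[Si](CC)(CC)OC[C@]1(C)C=CC[C@@]2(C)C(=O)OC(=O)[C@H]12 | intermediate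
16 | 3a,7-dimethyl-7-[(triethylsilyloxy)methyl]-3a,4,7,7a-tetrahydro-2-benzofuran-1,3-dione, cis-fused (C10 methyl cis to the anhydride ring, CH2OSiEt3 trans to it) | CC[Si](CC)(CC)OC[C@]1(C)C=CC[C@@]2(C)C(=O)OC(=O)[C@@H]12 | intermediate
17 | 3a,7-dimethyl-7-[(triethylsilyloxy)methyl]hexahydro-2-benzofuran-1,3-dione, cis-fused (same relative configuration as 16) | CC[Si](CC)(CC)OC[C@]1(C)CCC[C@@]2(C)C(=O)OC(=O)[C@@H]12 | intermediate
18 | 1-(triphenylphosphoranylidene)propan-2-one | CC(=O)C=P(c1ccccc1)(c1ccccc1)c1ccccc1 | starting material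
19 | 3a,7-dimethyl-1,3-dioxo-octahydro-2-benzofuran-7-carbaldehyde, cis-fused (CHO trans to the anhydride ring) | O=C[C@]1(C)CCC[C@@]2(C)C(=O)OC(=O)[C@@H]12 | intermediate
20 | 3a,7-dimethyl-7-[(1E)-3-oxobut-1-en-1-yl]hexahydro-2-benzofuran-1,3-dione, cis-fused (enone chain trans to the anhydride ring) | CC(=O)/C=C/[C@]1(C)CCC[C@@]2(C)C(=O)OC(=O)[C@@H]12 | intermediate
21 | 7-[(1E)-3-(tert-butyldimethylsilyloxy)buta-1,3-dien-1-yl]-3a,7-dimethylhexahydro-2-benzofuran-1,3-dione (same configuration as 20) | C=C(O[Si](C)(C)C(C)(C)C)/C=C/[C@]1(C)CCC[C@@]2(C)C(=O)OC(=O)[C@@H]12 | intermediate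
22 | pent-4-ynal | C#CCCC=O | starting material
23 | formaldehyde | C=O | starting material
24 | 2-methylidenepent-4-ynal (2-propargylacrolein) | C=C(CC#C)C=O | intermediate
25 | cycloadduct, C11=C12 tert-butyldimethylsilyl enol ether (C8 formyl cis, propargyl trans to ring A at C9) | C#CC[C@]1(C=O)CCC(O[Si](C)(C)C(C)(C)C)=C[C@H]1[C@]1(C)CCC[C@@]2(C)C(=O)OC(=O)[C@@H]12 | intermediate
26 | (4R,5S,8R,9S,10S) keto aldehyde: 4-formyl-4-(prop-2-yn-1-yl)cyclohexanone carrying at C9 the ring-A anhydride (kaurane locants; CHO cis, propargyl trans to ring A) | C#CC[C@]1(C=O)CCC(=O)C[C@H]1[C@]1(C)CCC[C@@]2(C)C(=O)OC(=O)[C@@H]12 | intermediate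
27 | (4R,5S,8R,9S,10S) C12=C13 triisopropylsilyl enol ether of 26 | C#CC[C@]1(C=O)CC=C(O[Si](C(C)C)(C(C)C)C(C)C)C[C@H]1[C@]1(C)CCC[C@@]2(C)C(=O)OC(=O)[C@@H]12 | intermediate
28 | (4R,5S,8R,9S,10S,13R)-7,12-dioxo-6,7-secokaur-16-ene-6,19-dioic anhydride | C=C1C[C@]2(C=O)C[C@H]1C(=O)C[C@H]2[C@]1(C)CCC[C@@]2(C)C(=O)OC(=O)[C@@H]12 | intermediate
29 | (4R,5S,8R,9S,10S,13R)-7,12-dioxo-6,7-secokaur-16-ene-6,19-dioic acid (CNP0320711.1) | C=C1C[C@]2(C=O)C[C@H]1C(=O)C[C@H]2[C@]1(C)CCC[C@@](C)(C(=O)O)[C@H]1C(=O)O | target

Total step count: 16. Longest linear sequence: 13 steps (steps 1–3, 6–11, 13–16).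

Steps most likely to fail

Step 13. The asynchronous cycloaddition may stop after the first bond (C13–C14) because closure of C8–C9, between a quaternary carbon and a carbon next to quaternary C10, is slow. It may also close with eroded endo and facial selectivity if catalyst and chiral diene are mismatched. The fallback builds ring C in two separately promoted bond formations. It sets out from 21 and 24: a Mukaiyama–Michael addition catalysed by t-BuMe2SiNTf2 at −78 °C should stop, after silyl transfer, at the open-chain enone carrying the aldehyde as its tert-butyldimethylsilyl enol ether F1. TiCl4 at −78 °C should then force the intramolecular Mukaiyama–Michael closure of C8 onto C9 through a chair with ring A equatorial (substrate control). Aqueous work-up comes back to the route at 26.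

Step 6. The Z-methyl group on the diene terminus disfavours the s-cis conformer, so the bulky aluminium-chelated imide may fail to engage and the diene may be lost to cationic oligomerisation. The fallback uses a smaller formyl-activated dienophile under catalyst control and sets out from 5 and 7. Wittig reaction of 7 with excess aqueous glyoxal should give tert-butyl (2E)-2-methyl-4-oxobut-2-enoate F2. Its Diels–Alder reaction with 5 under a chiral oxazaborolidinium triflimide (formyl endo, same regiochemistry) should give the ring-A aldehyde F3. Pinnick oxidation (NaClO2, NaH2PO4, 2-methylbut-2-ene) comes back to the route at 13.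

Step 15. The gold-activated alkyne may be captured by the C7 formyl oxygen (carbonyl-assisted hydration), or the enol ether may be protodesilylated before C–C bond formation, because the reactive chair needs ring A and the propargyl arm both axial. The fallback is a radical closure that sets out from 27. N-Iodosuccinimide should give the C13 α-iodo ketone F4. Iodine-atom-transfer cyclisation ((Bu3Sn)2 cat., hν, benzene; 5-exo-dig) should give the exocyclic vinyl iodide F5. Reduction with Bu3SnH/AIBN comes back to the route at 28.

Further compounds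
F1 | step 13 | open-chain Michael adduct: 2-(prop-2-yn-1-yl)-5-oxo-7-(ring-A anhydride)hept-6-enal as its tert-butyldimethylsilyl enol ether | CC(C)(C)[Si](C)(C)OC=C(CC#C)CCC(=O)/C=C/[C@]1(C)CCC[C@@]2(C)C(=O)OC(=O)[C@@H]12
F2 | step 6 | tert-butyl (2E)-2-methyl-4-oxobut-2-enoate | O=C/C=C(\C)C(=O)OC(C)(C)C
F3 | step 6 | tert-butyl 2-formyl-1,3-dimethyl-3-[(triethylsilyloxy)methyl]cyclohex-4-ene-1-carboxylate (CHO cis to the C4 methyl and to CH2OSiEt3) | CC[Si](CC)(CC)OC[C@]1(C)C=CC[C@@](C)(C(=O)OC(C)(C)C)[C@@H]1C=O
F4 | step 15 | C13 α-iodo ketone derived from 27 | C#CC[C@]1(C=O)CC(I)C(=O)C[C@H]1[C@]1(C)CCC[C@@]2(C)C(=O)OC(=O)[C@@H]12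
F5 | step 15 | 17-iodo derivative of 28 (exocyclic vinyl iodide) | IC=C1C[C@]2(C=O)C[C@H]1C(=O)C[C@H]2[C@]1(C)CCC[C@@]2(C)C(=O)OC(=O)[C@@H]12
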